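**Retrosynthetic overview**
1. Oxetane last: the C7–O bond is closed from a lactol (via its anomeric bromide) onto the C2 tertiary alcohol; C3–Br and C2–OH come from bromide opening of a C2–C3 epoxide.
2. The epoxide is delivered by the C7 hydroxymethyl group; the oxolane (lactol) forms from the C9 alcohol and the C7 aldehyde; C9 is set by CBS reduction of an isopropenyl ketone.
3. The vinyl bromide comes from the C5 ketone via dienyl triflate and stannane; the C2 methyl comes from the C2 ketone via enol triflate.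
4. The cyclohexane ring and the quaternary C1 come from an epoxide-initiated cyclisation of an α-substituted β-keto ester, with C1 relayed from an (S)-epoxide.
5. Key C1–C2 bond: crossed Claisen condensation of dimethyl succinate enolate with an (S)-epoxy ester. Ring order: cyclohexane, then oxolane, then oxetane.

Assumption: locants C1–C10 in the comments follow the target (C1 spiro carbon, C2 C(Me)O, C3 CHBr, C4 =CH, C5 =CBr, C6 CMe2, C7 acetal CH, C8 CH2, C9 OCH, C10 isopropenyl carbon), and the L-fructose-derived Shi ketone is bought.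

**Route**

Step 1
Reactants: 1 2-methylbut-3-en-2-ol; 2 trimethyl orthoacetate
Product: 4 methyl 5-methylhex-4-enoate, via mixed ketene acetal 3 (not isolated)
Conditions: EtCO2H (cat.), neat, 110–140 °C, MeOH distilled off
Reagents that add atoms: none
Why: Johnson–Claisen rearrangement: the ketene acetal of the tertiary allylic alcohol undergoes a [3,3]-shift to the γ,δ-unsaturated ester with the prenyl terminus; no stereocentre.

Step 2
Reactants: 4 methyl 5-methylhex-4-enoate
Product: 5 methyl 3-[(2S)-3,3-dimethyloxiran-2-yl]propanoate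
Conditions: L-fructose-derived Shi ketone (1,2:4,5-di-O-isopropylidene-β-L-erythro-2,3-hexodiulo-2,6-pyranose, 30 mol %), KHSO5 (as 2KHSO5·KHSO4·K2SO4), K2CO3, Bu4NHSO4, MeCN–CH2(OMe)2–aq. Na2B4O7 buffer, 0 °C
Reagents that add atoms: potassium peroxymonosulfate, [K+].[O-]S(=O)(=O)OO
Why: Shi asymmetric epoxidation (chiral dioxirane, spiro transition state) of the trisubstituted alkene; the L-fructose-derived ketone gives the (S)-epoxide, the mirror image of the (R)-epoxide obtained with the common D-fructose ketone.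

Step 3
Reactants: 5 methyl 3-[(2S)-3,3-dimethyloxiran-2-yl]propanoate; 6 dimethyl succinate
Product: 8 dimethyl 2-{3-[(2S)-3,3-dimethyloxiran-2-yl]propanoyl}butanedioate (C2 epimers), via lithium enolate of dimethyl succinate 7 (not isolated)
Conditions: LiN(i-Pr)2 (2.2 equiv), 6 (2.3 equiv), THF, −78 °C; then 5 (1.0 equiv), −78 to −30 °C; AcOH quench
Reagents that add atoms: none
Why: Crossed Claisen condensation: the preformed lithium ester enolate adds to the methyl ester of 5 and the second equivalent deprotonates the β-keto ester as it forms, which drives the reaction; the new C1 centre is enolisable and is fixed only in step 4.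

Step 4
Reactants: 8 dimethyl 2-{3-[(2S)-3,3-dimethyloxiran-2-yl]propanoyl}butanedioate
Product: 9 methyl (1S,3S)-3-hydroxy-1-(2-methoxy-2-oxoethyl)-2,2-dimethyl-6-oxocyclohexane-1-carboxylate
Conditions: SnCl4 (1.5 equiv), CH2Cl2, −78 to −30 °C, cold aqueous NaHCO3 quench
Reagents that add atoms: none
Why: Epoxide-initiated cationic cyclisation (6-endo attack of the tin-chelated Z-enol on the tertiary epoxide carbon) through a chair with the C5–O bond equatorial and the ester carbonyl cis to the enol oxygen, so the ester ends up cis to the C5 hydroxyl and the quaternary C1 is set from the (S)-epoxide.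

Step 5
Reactants: 9 methyl (1S,3S)-3-hydroxy-1-(2-methoxy-2-oxoethyl)-2,2-dimethyl-6-oxocyclohexane-1-carboxylate
Product: 10 methyl (1S,3S)-1-(2-methoxy-2-oxoethyl)-2,2-dimethyl-6-oxo-3-[(triethylsilyl)oxy]cyclohexane-1-carboxylate
Conditions: Et3SiOTf, 2,6-lutidine, CH2Cl2, −78 °C
Reagents that add atoms: triethylsilyl trifluoromethanesulfonate, CC[Si](CC)(CC)OS(=O)(=O)C(F)(F)F
Why: Silylation of the hindered secondary alcohol with the reactive silyl triflate keeps it out of the enolate chemistry; no stereocentre changes.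

Step 6
Reactants: 10 methyl (1S,3S)-1-(2-methoxy-2-oxoethyl)-2,2-dimethyl-6-oxo-3-[(triethylsilyl)oxy]cyclohexane-1-carboxylate
Product: 12 methyl (1S,5S)-1-(2-methoxy-2-oxoethyl)-6,6-dimethyl-5-[(triethylsilyl)oxy]-2-[(trifluoromethanesulfonyl)oxy]cyclohex-2-ene-1-carboxylate, via potassium enolate 11 (not isolated)
Conditions: KN(SiMe3)2, THF, −78 °C; then PhNTf2, −78 to 0 °C
Reagents that add atoms: N-phenylbis(trifluoromethanesulfonimide), FC(F)(F)S(=O)(=O)N(c1ccccc1)S(=O)(=O)C(F)(F)F
Why: Kinetic enolisation can only occur at C3 because C1 is quaternary and the ester α-hydrogens are far less acidic; O-sulfonylation of the enolate gives the enol triflate.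

Step 7
Reactants: 12 methyl (1S,5S)-1-(2-methoxy-2-oxoethyl)-6,6-dimethyl-5-[(triethylsilyl)oxy]-2-[(trifluoromethanesulfonyl)oxy]cyclohex-2-ene-1-carboxylate
Product: 13 methyl (1R,5S)-1-(2-methoxy-2-oxoethyl)-2,6,6-trimethyl-5-[(triethylsilyl)oxy]cyclohex-2-ene-1-carboxylate
Conditions: MeZnCl, Pd(PPh3)4 (5 mol %), THF, 50 °C
Reagents that add atoms: methylzinc chloride, C[Zn]Cl
Why: Negishi cross-coupling of the alkenyl triflate with the methylzinc reagent installs the C2 methyl group and tolerates both esters (the C1 descriptor changes only through priorities).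

Step 8
Reactants: 13 methyl (1R,5S)-1-(2-methoxy-2-oxoethyl)-2,6,6-trimethyl-5-[(triethylsilyl)oxy]cyclohex-2-ene-1-carboxylate
Product: 14 methyl (1R,5S)-5-hydroxy-1-(2-methoxy-2-oxoethyl)-2,6,6-trimethylcyclohex-2-ene-1-carboxylate
Conditions: pyridinium p-toluenesulfonate (0.2 equiv), MeOH, 40 °C
Reagents that add atoms: none
Why: Acid-catalysed methanolysis removes the triethylsilyl ether under conditions too mild to lactonise the cis hydroxy ester.

Step 9
Reactants: 14 methyl (1R,5S)-5-hydroxy-1-(2-methoxy-2-oxoethyl)-2,6,6-trimethylcyclohex-2-ene-1-carboxylate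
Product: 15 methyl (1R)-1-(2-methoxy-2-oxoethyl)-2,6,6-trimethyl-5-oxocyclohex-2-ene-1-carboxylate
Conditions: Dess–Martin periodinane, pyridine, CH2Cl2, 0 °C to rt
Reagents that add atoms: none
Why: Dess–Martin oxidation gives the C5 ketone, which can enolise only towards C4 because C6 is quaternary.

Step 10
Reactants: 15 methyl (1R)-1-(2-methoxy-2-oxoethyl)-2,6,6-trimethyl-5-oxocyclohex-2-ene-1-carboxylate
Product: 17 methyl (1R)-1-(2-methoxy-2-oxoethyl)-2,6,6-trimethyl-5-[(trifluoromethanesulfonyl)oxy]cyclohexa-2,4-diene-1-carboxylate, via potassium dienolate 16 (not isolated)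
Conditions: KN(SiMe3)2, THF, −78 °C; then PhNTf2, −78 to 0 °C
Reagents that add atoms: N-phenylbis(trifluoromethanesulfonimide), FC(F)(F)S(=O)(=O)N(c1ccccc1)S(=O)(=O)C(F)(F)F
Why: Deprotonation at C4 (α to the ketone and allylic) gives the dienolate, and O-sulfonylation fixes the C2=C3–C4=C5 diene as the dienyl triflate.

Step 11
Reactants: 17 methyl (1R)-1-(2-methoxy-2-oxoethyl)-2,6,6-trimethyl-5-[(trifluoromethanesulfonyl)oxy]cyclohexa-2,4-diene-1-carboxylate
Product: 18 methyl (1R)-1-(2-methoxy-2-oxoethyl)-2,6,6-trimethyl-5-(trimethylstannyl)cyclohexa-2,4-diene-1-carboxylate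
Conditions: Me3SnSnMe3, Pd(PPh3)4 (5 mol %), LiCl, THF, 65 °C
Reagents that add atoms: hexamethylditin, C[Sn](C)(C)[Sn](C)(C)C
Why: Palladium-catalysed stannylation of the alkenyl triflate with the ditin (Stille-type triflate–tin exchange, LiCl-assisted) turns the C–O bond into a C–Sn bond.

Step 12
Reactants: 18 methyl (1R)-1-(2-methoxy-2-oxoethyl)-2,6,6-trimethyl-5-(trimethylstannyl)cyclohexa-2,4-diene-1-carboxylate
Product: 19 methyl (1R)-5-bromo-1-(2-methoxy-2-oxoethyl)-2,6,6-trimethylcyclohexa-2,4-diene-1-carboxylate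
Conditions: N-bromosuccinimide (1.0 equiv), CH2Cl2, −78 to 0 °C
Reagents that add atoms: N-bromosuccinimide, BrN1C(=O)CCC1=O
Why: Ipso-bromodestannylation: electrophilic bromine replaces tin at C5 much faster than it adds to the alkenes, giving the vinyl bromide regiospecifically.

Step 13
Reactants: 19 methyl (1R)-5-bromo-1-(2-methoxy-2-oxoethyl)-2,6,6-trimethylcyclohexa-2,4-diene-1-carboxylate
Product: 20 methyl (1R)-5-bromo-1-{2-[methoxy(methyl)amino]-2-oxoethyl}-2,6,6-trimethylcyclohexa-2,4-diene-1-carboxylate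
Conditions: MeNH(OMe)·HCl (1.5 equiv), i-PrMgCl (3.0 equiv), THF, −20 °C
Reagents that add atoms: N,O-dimethylhydroxylamine hydrochloride, CNOC.Cl
Why: Weinreb amidation with the magnesium amide is chemoselective for the unhindered CH2CO2Me ester because the ester on the quaternary carbon is shielded by C2 and C6.

Step 14
Reactants: 20 methyl (1R)-5-bromo-1-{2-[methoxy(methyl)amino]-2-oxoethyl}-2,6,6-trimethylcyclohexa-2,4-diene-1-carboxylate
Product: 21 methyl (1R)-5-bromo-2,6,6-trimethyl-1-(3-methyl-2-oxobut-3-en-1-yl)cyclohexa-2,4-diene-1-carboxylate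
Conditions: CH2=C(CH3)MgBr, THF, −20 to 0 °C; aqueous NH4Cl
Reagents that add atoms: isopropenylmagnesium bromide, CC(=C)[Mg]Br
Why: Grignard addition to the Weinreb amide stops at the ketone stage through the stable magnesium chelate, giving the isopropenyl ketone.

Step 15
Reactants: 21 methyl (1R)-5-bromo-2,6,6-trimethyl-1-(3-methyl-2-oxobut-3-en-1-yl)cyclohexa-2,4-diene-1-carboxylate
Product: 22 methyl (1R)-5-bromo-1-[(2R)-2-hydroxy-3-methylbut-3-en-1-yl]-2,6,6-trimethylcyclohexa-2,4-diene-1-carboxylate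
Conditions: (S)-1-methyl-3,3-diphenyltetrahydro-1H,3H-pyrrolo[1,2-c][1,3,2]oxazaborole (20 mol %), catecholborane, toluene, −78 °C
Reagents that add atoms: none
Why: Corey–Bakshi–Shibata reduction: the isopropenyl group acts as the large substituent, so the (S)-catalyst gives the (R)-allylic alcohol at C9, and catecholborane at low temperature avoids hydroboration.

Step 16
Reactants: 22 methyl (1R)-5-bromo-1-[(2R)-2-hydroxy-3-methylbut-3-en-1-yl]-2,6,6-trimethylcyclohexa-2,4-diene-1-carboxylate
Product: 23 methyl (1R)-5-bromo-1-{(2R)-2-[(tert-butyldimethylsilyl)oxy]-3-methylbut-3-en-1-yl}-2,6,6-trimethylcyclohexa-2,4-diene-1-carboxylate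
Conditions: t-BuMe2SiOTf, 2,6-lutidine, CH2Cl2, −78 °C
Reagents that add atoms: tert-butyldimethylsilyl trifluoromethanesulfonate, CC(C)(C)[Si](C)(C)OS(=O)(=O)C(F)(F)F
Why: Silylation protects the C9 alcohol, prevents lactonisation onto the ester and keeps the isopropenyl alkene out of the later directed epoxidation.

Step 17
Reactants: 23 methyl (1R)-5-bromo-1-{(2R)-2-[(tert-butyldimethylsilyl)oxy]-3-methylbut-3-en-1-yl}-2,6,6-trimethylcyclohexa-2,4-diene-1-carboxylate
Product: 24 [(1R)-5-bromo-1-{(2R)-2-[(tert-butyldimethylsilyl)oxy]-3-methylbut-3-en-1-yl}-2,6,6-trimethylcyclohexa-2,4-dien-1-yl]methanol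
Conditions: LiAlH4, Et2O, 0 °C to rt
Reagents that add atoms: none
Why: LiAlH4 reduces the hindered neopentyl ester to the primary alcohol that will direct the epoxidation, leaving vinyl bromide and silyl ether untouched.

Step 18
Reactants: 24 [(1R)-5-bromo-1-{(2R)-2-[(tert-butyldimethylsilyl)oxy]-3-methylbut-3-en-1-yl}-2,6,6-trimethylcyclohexa-2,4-dien-1-yl]methanol
Product: 25 [(1R,5R,6S)-3-bromo-5-{(2R)-2-[(tert-butyldimethylsilyl)oxy]-3-methylbut-3-en-1-yl}-4,4,6-trimethyl-7-oxabicyclo[4.1.0]hept-2-en-5-yl]methanol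
Conditions: VO(acac)2 (5 mol %), t-BuOOH, CH2Cl2, 0 °C to rt
Reagents that add atoms: tert-butyl hydroperoxide, CC(C)(C)OO
Why: Vanadium-catalysed hydroxyl-directed epoxidation of the homoallylic alcohol: oxygen is delivered within the vanadate ester to the electron-rich C2=C3 alkene on the face of the CH2OH group, which sets C2 and C3 with the epoxide cis to C7.

Step 19
Reactants: 25 [(1R,5R,6S)-3-bromo-5-{(2R)-2-[(tert-butyldimethylsilyl)oxy]-3-methylbut-3-en-1-yl}-4,4,6-trimethyl-7-oxabicyclo[4.1.0]hept-2-en-5-yl]methanol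
Product: 26 (1R,5S,6S)-3-bromo-5-{(2R)-2-[(tert-butyldimethylsilyl)oxy]-3-methylbut-3-en-1-yl}-4,4,6-trimethyl-7-oxabicyclo[4.1.0]hept-2-ene-5-carbaldehyde
Conditions: Dess–Martin periodinane, pyridine, CH2Cl2, 0 °C
Reagents that add atoms: none
Why: Buffered Dess–Martin oxidation gives the non-enolisable aldehyde without opening the vinyl epoxide.

Step 20
Reactants: 26 (1R,5S,6S)-3-bromo-5-{(2R)-2-[(tert-butyldimethylsilyl)oxy]-3-methylbut-3-en-1-yl}-4,4,6-trimethyl-7-oxabicyclo[4.1.0]hept-2-ene-5-carbaldehyde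
Product: 28 epoxy lactol (1S,2S,3R,9R; both C7 anomers): the 5-bromo-2,6,6-trimethylcyclohex-4-ene ring carrying the 2,3-epoxide and spiro-fused at C1 to a 2-hydroxy-5-isopropenyloxolane, via hydroxy aldehyde 27 (not isolated)
Conditions: Bu4NF, AcOH (1:1), THF, 0 °C
Reagents that add atoms: none
Why: Fluoride desilylation frees the C9 hydroxyl, which adds to the neighbouring aldehyde to form the five-membered lactol (oxolane ring).

Step 21
Reactants: 28 epoxy lactol
Product: 29 bromohydrin lactol (1S,2S,3S,9R; both C7 anomers): as 28 but with C2–OH (cis to C7) and C3–Br (trans to that OH) in place of the epoxide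
Conditions: Li2NiBr4 (made from LiBr and NiBr2 in THF), THF, 0 °C; pH 7 buffer
Reagents that add atoms: dilithium tetrabromonickelate, [Li+].[Li+].Br[Ni-2](Br)(Br)Br
Why: SN2 opening of the vinyl epoxide by soft bromide at the allylic, less substituted C3 with inversion gives the trans-bromohydrin, so C3–Br is anti to the C2 oxygen that stays cis to C7.

Step 22
Reactants: 29 bromohydrin lactol
Product: 31 target CNP0141320.1 (1S,2S,3S,7S,9R), via anomeric bromide 30 (not isolated)
Conditions: PPh3, CBr4, i-Pr2NEt, 4 Å molecular sieves, CH2Cl2, −40 to 0 °C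
Reagents that add atoms: none
Why: Appel-type activation turns the lactol into the anomeric bromide, whose oxocarbenium ion is trapped by the cis tertiary C2 hydroxyl in an intramolecular Koenigs–Knorr-type glycosylation (4-exo) while the amine removes HBr, so the strained oxetane acetal forms irreversibly; C7 follows from the cis ring fusion.

**Compound list**
1 | 2-methylbut-3-en-2-ol | CC(C)(O)C=C | starting material
2 | trimethyl orthoacetate | CC(OC)(OC)OC | starting material
3 | 1-methoxy-1-[(2-methylbut-3-en-2-yl)oxy]ethene (mixed ketene acetal, not isolated) | C=C(OC)OC(C)(C)C=C | intermediate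
4 | methyl 5-methylhex-4-enoate | COC(=O)CCC=C(C)C | intermediate
5 | methyl 3-[(2S)-3,3-dimethyloxiran-2-yl]propanoate | COC(=O)CC[C@@H]1OC1(C)C | intermediate
6 | dimethyl succinate | COC(=O)CCC(=O)OC | starting material
7 | lithium enolate of dimethyl succinate (not isolated) | COC(=O)CC=C(OC)O[Li] | intermediate
8 | dimethyl 2-{3-[(2S)-3,3-dimethyloxiran-2-yl]propanoyl}butanedioate (C2 epimers) | COC(=O)CC(C(=O)OC)C(=O)CC[C@@H]1OC1(C)C | intermediate
9 | methyl (1S,3S)-3-hydroxy-1-(2-methoxy-2-oxoethyl)-2,2-dimethyl-6-oxocyclohexane-1-carboxylate | COC(=O)[C@]1(CC(=O)OC)C(=O)CC[C@H](O)C1(C)C | intermediate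
10 | methyl (1S,3S)-1-(2-methoxy-2-oxoethyl)-2,2-dimethyl-6-oxo-3-[(triethylsilyl)oxy]cyclohexane-1-carboxylate | COC(=O)[C@]1(CC(=O)OC)C(=O)CC[C@H](O[Si](CC)(CC)CC)C1(C)C | intermediate
11 | potassium enolate of 10 (C2–OK, C2=C3; not isolated) | COC(=O)[C@]1(CC(=O)OC)C(O[K])=CC[C@H](O[Si](CC)(CC)CC)C1(C)C | intermediate
12 | methyl (1S,5S)-1-(2-methoxy-2-oxoethyl)-6,6-dimethyl-5-[(triethylsilyl)oxy]-2-[(trifluoromethanesulfonyl)oxy]cyclohex-2-ene-1-carboxylate | COC(=O)[C@]1(CC(=O)OC)C(OS(=O)(=O)C(F)(F)F)=CC[C@H](O[Si](CC)(CC)CC)C1(C)C | intermediate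
13 | methyl (1R,5S)-1-(2-methoxy-2-oxoethyl)-2,6,6-trimethyl-5-[(triethylsilyl)oxy]cyclohex-2-ene-1-carboxylate | COC(=O)[C@]1(CC(=O)OC)C(C)=CC[C@H](O[Si](CC)(CC)CC)C1(C)C | intermediate
14 | methyl (1R,5S)-5-hydroxy-1-(2-methoxy-2-oxoethyl)-2,6,6-trimethylcyclohex-2-ene-1-carboxylate | COC(=O)[C@]1(CC(=O)OC)C(C)=CC[C@H](O)C1(C)C | intermediate
15 | methyl (1R)-1-(2-methoxy-2-oxoethyl)-2,6,6-trimethyl-5-oxocyclohex-2-ene-1-carboxylate | COC(=O)[C@]1(CC(=O)OC)C(C)=CCC(=O)C1(C)C | intermediate
16 | potassium dienolate of 15 (C5–OK, C2=C3–C4=C5; not isolated) | COC(=O)[C@]1(CC(=O)OC)C(C)=CC=C(O[K])C1(C)C | intermediate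
17 | methyl (1R)-1-(2-methoxy-2-oxoethyl)-2,6,6-trimethyl-5-[(trifluoromethanesulfonyl)oxy]cyclohexa-2,4-diene-1-carboxylate | COC(=O)[C@]1(CC(=O)OC)C(C)=CC=C(OS(=O)(=O)C(F)(F)F)C1(C)C | intermediate
18 | methyl (1R)-1-(2-methoxy-2-oxoethyl)-2,6,6-trimethyl-5-(trimethylstannyl)cyclohexa-2,4-diene-1-carboxylate | COC(=O)[C@]1(CC(=O)OC)C(C)=CC=C([Sn](C)(C)C)C1(C)C | intermediate
19 | methyl (1R)-5-bromo-1-(2-methoxy-2-oxoethyl)-2,6,6-trimethylcyclohexa-2,4-diene-1-carboxylate | COC(=O)[C@]1(CC(=O)OC)C(C)=CC=C(Br)C1(C)C | intermediate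
20 | methyl (1R)-5-bromo-1-{2-[methoxy(methyl)amino]-2-oxoethyl}-2,6,6-trimethylcyclohexa-2,4-diene-1-carboxylate | COC(=O)[C@]1(CC(=O)N(C)OC)C(C)=CC=C(Br)C1(C)C | intermediate
21 | methyl (1R)-5-bromo-2,6,6-trimethyl-1-(3-methyl-2-oxobut-3-en-1-yl)cyclohexa-2,4-diene-1-carboxylate | COC(=O)[C@]1(CC(=O)C(C)=C)C(C)=CC=C(Br)C1(C)C | intermediate
22 | methyl (1R)-5-bromo-1-[(2R)-2-hydroxy-3-methylbut-3-en-1-yl]-2,6,6-trimethylcyclohexa-2,4-diene-1-carboxylate | COC(=O)[C@]1(C[C@@H](O)C(C)=C)C(C)=CC=C(Br)C1(C)C | intermediate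
23 | methyl (1R)-5-bromo-1-{(2R)-2-[(tert-butyldimethylsilyl)oxy]-3-methylbut-3-en-1-yl}-2,6,6-trimethylcyclohexa-2,4-diene-1-carboxylate | COC(=O)[C@]1(C[C@@H](O[Si](C)(C)C(C)(C)C)C(C)=C)C(C)=CC=C(Br)C1(C)C | intermediate
24 | [(1R)-5-bromo-1-{(2R)-2-[(tert-butyldimethylsilyl)oxy]-3-methylbut-3-en-1-yl}-2,6,6-trimethylcyclohexa-2,4-dien-1-yl]methanol | OC[C@]1(C[C@@H](O[Si](C)(C)C(C)(C)C)C(C)=C)C(C)=CC=C(Br)C1(C)C | intermediate
25 | [(1R,5R,6S)-3-bromo-5-{(2R)-2-[(tert-butyldimethylsilyl)oxy]-3-methylbut-3-en-1-yl}-4,4,6-trimethyl-7-oxabicyclo[4.1.0]hept-2-en-5-yl]methanol (epoxide cis to CH2OH) | OC[C@]1(C[C@@H](O[Si](C)(C)C(C)(C)C)C(C)=C)[C@]2(C)O[C@@H]2C=C(Br)C1(C)C | intermediate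
26 | (1R,5S,6S)-3-bromo-5-{(2R)-2-[(tert-butyldimethylsilyl)oxy]-3-methylbut-3-en-1-yl}-4,4,6-trimethyl-7-oxabicyclo[4.1.0]hept-2-ene-5-carbaldehyde | O=C[C@]1(C[C@@H](O[Si](C)(C)C(C)(C)C)C(C)=C)[C@]2(C)O[C@@H]2C=C(Br)C1(C)C | intermediate
27 | hydroxy aldehyde: 26 with free C9–OH (1S,2S,3R,9R; not isolated) | O=C[C@]1(C[C@@H](O)C(C)=C)[C@]2(C)O[C@@H]2C=C(Br)C1(C)C | intermediate
28 | epoxy lactol (1S,2S,3R,9R; C7 anomers): 5-bromo-2,6,6-trimethyl-2,3-epoxycyclohex-4-ene spiro-fused at C1 to 2-hydroxy-5-isopropenyloxolane | C=C(C)[C@H]1C[C@@]2(C(O)O1)[C@]3(C)O[C@@H]3C=C(Br)C2(C)C | intermediate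
29 | bromohydrin lactol (1S,2S,3S,9R; C7 anomers): as 28 with C2–OH cis to C7 and C3–Br trans to it | C=C(C)[C@H]1C[C@@]2(C(O)O1)[C@](C)(O)[C@@H](Br)C=C(Br)C2(C)C | intermediate
30 | anomeric bromide: 29 with Br in place of the lactol OH at C7 (not isolated) | C=C(C)[C@H]1C[C@@]2(C(Br)O1)[C@](C)(O)[C@@H](Br)C=C(Br)C2(C)C | intermediate
31 | CNP0141320.1 (1S,2S,3S,7S,9R): 3,5-dibromo-2,6,6-trimethylcyclohex-4-ene spiro-fused at C1 to the 9-isopropenyl oxolane and bridged C2–O–C7 by the oxetane | C=C(C)[C@H]1C[C@@]23[C@@H](O1)O[C@]2(C)[C@@H](Br)C=C(Br)C3(C)C | target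

**Step count**
Total steps: 22. Longest linear sequence: 22 (1 to 31).

**Three steps most likely to fail**

Step 22 (oxetane acetal closure). The neutral tertiary hydroxyl may not capture the anomeric cation fast enough to beat dimerisation or return to the lactol. The fallback sets out from 24 and comes back at 31. Oxidise 24 with Dess–Martin periodinane to the dienyl aldehyde F1. Remove the silyl group with Bu4NF/AcOH so that the C9 hydroxyl closes onto the aldehyde to give the diene lactol F2. Treat F2 at −78 °C in CH2Cl2 with one equivalent of 2,4,4,6-tetrabromocyclohexa-2,5-dienone. Bromonium formation on the C2=C3 alkene and 4-exo capture at the tertiary C2 by the lactol hydroxyl (possible only cis to C7) gives 31 directly, with bromine at C3 anti to the new C–O bond. This forms the oxetane C–O bond at C2 instead of at C7 and replaces steps 18–22. The hazard is competing attack of the bromonium source on the isopropenyl group or at the diene terminus, which is why it is not the main route.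

Step 4 (cyclisation building two adjacent quaternary carbons). O-alkylation of the enol or lactonisation of the cis hydroxy ester may compete. The fallback sets out from 5 and comes back at 10. Condense 5 with excess lithium enolate of methyl acetate to the α-unsubstituted epoxy β-keto ester F3. Cyclise F3 with SnCl4, the long-established unsubstituted case, to the hydroxy keto ester F4. Silylate with Et3SiOTf/2,6-lutidine to the silyl ether F5. Only then create the quaternary centre by alkylating F5 with methyl bromoacetate (K2CO3, acetone). Axial attack on the enolate half-chair with the silyloxy group equatorial places the new CH2CO2Me trans to the silyloxy group, which is 10; any C1 epimer is removed by chromatography.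

Step 3 (crossed Claisen between two enolisable esters). Proton exchange between enolate 7 and ester 5 can scramble the partners. The fallback sets out from 4 and comes back at 8. Convert 4 with MeNH(OMe)·HCl/i-PrMgCl into the Weinreb amide F6. Epoxidise with the same Shi system to the epoxy Weinreb amide F7. Acylate 1.2 equivalents of enolate 7 with F7 at −78 °C. The tetrahedral lithium chelate survives until work-up, so no second equivalent of base and no proton shuffling are involved, and 8 is released on quench.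

Further compounds
F1 | step 22 | (1R)-5-bromo-1-{(2R)-2-[(tert-butyldimethylsilyl)oxy]-3-methylbut-3-en-1-yl}-2,6,6-trimethylcyclohexa-2,4-diene-1-carbaldehyde | O=C[C@]1(C[C@@H](O[Si](C)(C)C(C)(C)C)C(C)=C)C(C)=CC=C(Br)C1(C)C
F2 | step 22 | diene lactol (1R,9R; C7 anomers): 5-bromo-2,6,6-trimethylcyclohexa-2,4-diene spiro-fused at C1 to 2-hydroxy-5-isopropenyloxolane | C=C(C)[C@H]1C[C@@]2(C(O)O1)C(C)=CC=C(Br)C2(C)C
F3 | step 4 | methyl 5-[(2S)-3,3-dimethyloxiran-2-yl]-3-oxopentanoate | COC(=O)CC(=O)CC[C@@H]1OC1(C)C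
F4 | step 4 | methyl (3S)-3-hydroxy-2,2-dimethyl-6-oxocyclohexane-1-carboxylate (C1 epimers) | COC(=O)C1C(=O)CC[C@H](O)C1(C)C
F5 | step 4 | methyl (3S)-2,2-dimethyl-6-oxo-3-[(triethylsilyl)oxy]cyclohexane-1-carboxylate (C1 epimers) | COC(=O)C1C(=O)CC[C@H](O[Si](CC)(CC)CC)C1(C)C
F6 | step 3 | N-methoxy-N,5-dimethylhex-4-enamide | CON(C)C(=O)CCC=C(C)C
F7 | step 3 | 3-[(2S)-3,3-dimethyloxiran-2-yl]-N-methoxy-N-methylpropanamide | CON(C)C(=O)CC[C@@H]1OC1(C)C
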